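The flavanone is cut at C3–C4 of the pyranone ring (ring C). The design exploits the fact that the ketone carbon C4 sits on ring A ortho to the ring oxygen O1 (C4–C4a–C8a–O1): an aldehyde at C4 and a 1-arylvinyl group on O1 hold the terminal olefin carbon (C3) beside the acyl carbon. One rhodium-catalysed hydroacylation then forms C3–C4, closes ring C and sets C2 by hydride transfer. The precursor is a per-silylated 2-(1-arylvinyloxy)benzaldehyde carrying the Z side chain at the future C8, assembled from 4-bromoresorcinol, a Z-allylic bromide and protocatechuic acid via aryl ester methylenation and a late bromine-to-aldehyde exchange.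

Key step: step 13

Abbreviations: TBS = tert-butyldimethylsilyl, MOM = methoxymethyl, TMPH = 2,2,6,6-tetramethylpiperidine, DIC = N,N'-diisopropylcarbodiimide, DCE = 1,2-dichloroethane.

Design remark: all four hydroxyls are carried as TBS ethers. They are poor ligands for cationic rhodium and come off together with buffered fluoride, so no acid or base touches the molecule once C2 is set. The vinyl ether is made by methylenation of an aryl ester, so the hindered C–O bond arises by simple acylation and the aldehyde is introduced last.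

Assumption: the sense of induction of the new catalytic step cannot be predicted; the ligand enantiomer that delivers the 2S ketone in a pilot run is the one used.

Step 1
Reactants: 1 tert-butyldimethyl(prop-2-yn-1-yloxy)silane
Product: 3 ethyl 4-(tert-butyldimethylsilyloxy)but-2-ynoate, via lithium acetylide 2 (not isolated)
Conditions: n-BuLi, THF, −78 °C; ClCO2Et, −78 → 0 °C
Reagents that add atoms: ethyl chloroformate, CCOC(=O)Cl
Why: Acylation of a lithium acetylide: the terminal alkyne is deprotonated cleanly and the acetylide displaces chloride from the chloroformate to give the ynoate.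

Step 2
Reactants: 3 ethyl 4-(tert-butyldimethylsilyloxy)but-2-ynoate
Product: 5 ethyl (Z)-4-(tert-butyldimethylsilyloxy)-3-methylbut-2-enoate, via α-cuprio enoate 4 (not isolated)
Conditions: Me2CuLi (from MeLi, CuI), THF, −78 °C; aq NH4Cl at −78 °C
Reagents that add atoms: lithium dimethylcuprate, [Li+].C[Cu-]C
Why: Syn carbocupration (conjugate addition of a Gilman cuprate) of the ynoate places methyl and copper cis, and protonation at −78 °C with retention should leave CH2OTBS cis to the ester, i.e. the Z olefin.

Step 3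
Reactants: 5 ethyl (Z)-4-(tert-butyldimethylsilyloxy)-3-methylbut-2-enoate
Product: 6 (Z)-4-(tert-butyldimethylsilyloxy)-3-methylbut-2-en-1-ol
Conditions: DIBAL-H (2.2 equiv), CH2Cl2, −78 °C; Rochelle salt
Reagents that add atoms: none
Why: 1,2-Reduction of the conjugated ester with DIBAL-H should give the allylic alcohol without touching the olefin geometry, and the non-basic work-up avoids silyl migration to the cis hydroxyl.

Step 4
Reactants: 6 (Z)-4-(tert-butyldimethylsilyloxy)-3-methylbut-2-en-1-ol
Product: 7 tert-butyl{[(2Z)-4-bromo-2-methylbut-2-en-1-yl]oxy}dimethylsilane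
Conditions: CBr4, PPh3, CH2Cl2, 0 °C; used without storage
Reagents that add atoms: carbon tetrabromide, BrC(Br)(Br)Br
Why: Appel bromination converts the primary allylic alcohol into the bromide by SN2 displacement of the alkoxyphosphonium under neutral conditions, so the silyl ether and the Z olefin are kept.

Step 5
Reactants: 8 4-bromoresorcinol
Product: 9 1-bromo-2,4-bis(methoxymethoxy)benzene
Conditions: MOMCl (2.5 equiv), i-Pr2NEt, CH2Cl2, 0 °C → rt
Reagents that add atoms: chloromethyl methyl ether, COCCl
Why: Williamson-type O-alkylation of both phenols with the α-chloro ether installs two acetal groups that direct the next metalation.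

Step 6
Reactants: 9 1-bromo-2,4-bis(methoxymethoxy)benzene; 7 tert-butyl{[(2Z)-4-bromo-2-methylbut-2-en-1-yl]oxy}dimethylsilane
Product: 12 1-bromo-2,4-bis(methoxymethoxy)-3-[(Z)-4-(tert-butyldimethylsilyloxy)-3-methylbut-2-enyl]benzene, via aryllithium 10 (not isolated), via arylcopper 11 (not isolated)
Conditions: LiTMP (from TMPH, n-BuLi), THF, −78 °C; CuI, −78 → −30 °C; 7, −78 → 0 °C
Reagents that add atoms: none
Why: Directed ortho-metalation with a lithium amide (which does not exchange bromine) removes the C–H flanked by both MOM ethers, and the derived arylcopper should be allylated at the primary carbon of 7 (SN2-type copper-mediated allylation, as in resorcinol prenylations) with retention of the Z olefin.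

Step 7
Reactants: 12 1-bromo-2,4-bis(methoxymethoxy)-3-[(Z)-4-(tert-butyldimethylsilyloxy)-3-methylbut-2-enyl]benzene
Product: 13 4-bromo-2-[(Z)-4-hydroxy-3-methylbut-2-enyl]benzene-1,3-diol
Conditions: 2 M HCl in MeOH, rt
Reagents that add atoms: none
Why: Acid-catalysed acetal methanolysis removes both aryl MOM ethers together with the primary silyl ether, under conditions expected to be too mild to ionise the primary allylic alcohol or add a phenol to the trisubstituted olefin.

Step 8
Reactants: 13 4-bromo-2-[(Z)-4-hydroxy-3-methylbut-2-enyl]benzene-1,3-diol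
Product: 14 6-bromo-3-(tert-butyldimethylsilyloxy)-2-[(Z)-4-(tert-butyldimethylsilyloxy)-3-methylbut-2-enyl]phenol
Conditions: TBSCl (2.1 equiv), imidazole, CH2Cl2, 0 °C
Reagents that add atoms: tert-butyldimethylsilyl chloride, CC(C)(C)[Si](C)(C)Cl
Why: Sterically controlled silylation: the primary alcohol and the phenol with a single ortho neighbour should react, whereas the hydroxyl flanked by bromine and the side chain is hindered and electron-poor and stays free.

Step 9
Reactants: 15 3,4-dihydroxybenzoic acid
Product: 17 3,4-bis(tert-butyldimethylsilyloxy)benzoic acid, via silyl ester 16 (not isolated)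
Conditions: TBSCl (3.3 equiv), imidazole, DMF, rt; then AcOH/THF/H2O, rt
Reagents that add atoms: tert-butyldimethylsilyl chloride, CC(C)(C)[Si](C)(C)Cl
Why: Exhaustive silylation followed by selective hydrolysis of the far more labile silyl ester frees the acid and keeps the two aryl silyl ethers.

Step 10
Reactants: 14 6-bromo-3-(tert-butyldimethylsilyloxy)-2-[(Z)-4-(tert-butyldimethylsilyloxy)-3-methylbut-2-enyl]phenol; 17 3,4-bis(tert-butyldimethylsilyloxy)benzoic acid
Product: 18 6-bromo-3-(tert-butyldimethylsilyloxy)-2-[(Z)-4-(tert-butyldimethylsilyloxy)-3-methylbut-2-enyl]phenyl 3,4-bis(tert-butyldimethylsilyloxy)benzoate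
Conditions: DIC, DMAP (cat.), CH2Cl2, rt
Reagents that add atoms: none
Why: Steglich esterification: the acylpyridinium formed from the O-acylisourea is reactive enough to acylate the hindered ortho-bromophenol.

Step 11
Reactants: 18 6-bromo-3-(tert-butyldimethylsilyloxy)-2-[(Z)-4-(tert-butyldimethylsilyloxy)-3-methylbut-2-enyl]phenyl 3,4-bis(tert-butyldimethylsilyloxy)benzoate
Product: 19 1-bromo-2-{1-[3,4-bis(tert-butyldimethylsilyloxy)phenyl]vinyloxy}-4-(tert-butyldimethylsilyloxy)-3-[(Z)-4-(tert-butyldimethylsilyloxy)-3-methylbut-2-enyl]benzene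
Conditions: Tebbe reagent, pyridine (cat.), THF/toluene, −40 °C → rt; dilute aq NaOH quench; Et3N-deactivated silica
Reagents that add atoms: Tebbe reagent (cyclopentadienyl rings drawn σ-bonded), C[Al-]1(C)C[Ti](C2C=CC=C2)(C2C=CC=C2)[Cl+]1
Why: Tebbe methylenation of an aryl benzoate proceeds through an oxatitanacyclobutane to the 1-aryloxy-1-arylethene, and the aryl bromide, silyl ethers and trisubstituted olefin are inert to the titanium methylidene.

Step 12
Reactants: 19 1-bromo-2-{1-[3,4-bis(tert-butyldimethylsilyloxy)phenyl]vinyloxy}-4-(tert-butyldimethylsilyloxy)-3-[(Z)-4-(tert-butyldimethylsilyloxy)-3-methylbut-2-enyl]benzene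
Product: 21 2-{1-[3,4-bis(tert-butyldimethylsilyloxy)phenyl]vinyloxy}-4-(tert-butyldimethylsilyloxy)-3-[(Z)-4-(tert-butyldimethylsilyloxy)-3-methylbut-2-enyl]benzaldehyde, via aryllithium 20 (not isolated)
Conditions: n-BuLi, THF, −78 °C; DMF, −78 → 0 °C; aq NH4Cl; Et3N-deactivated silica
Reagents that add atoms: N,N-dimethylformamide, CN(C)C=O
Why: Bromine–lithium exchange at −78 °C is faster than any attack on the silyl ethers or the enol ether, and the aryllithium is formylated with DMF (Bouveault formylation) to place the aldehyde ortho to the vinyl ether oxygen.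

Step 13
Reactants: 21 2-{1-[3,4-bis(tert-butyldimethylsilyloxy)phenyl]vinyloxy}-4-(tert-butyldimethylsilyloxy)-3-[(Z)-4-(tert-butyldimethylsilyloxy)-3-methylbut-2-enyl]benzaldehyde
Product: 22 (2S)-2-[3,4-bis(tert-butyldimethylsilyloxy)phenyl]-7-(tert-butyldimethylsilyloxy)-8-[(Z)-4-(tert-butyldimethylsilyloxy)-3-methylbut-2-enyl]chroman-4-one
Conditions: [Rh(cod)2]SbF6 (10 mol %), the appropriate enantiomer of DTBM-SEGPHOS (11 mol %), H2 activation then Ar purge; 2,6-di-tert-butyl-4-methylpyridine (10 mol %), degassed DCE, 40 → 60 °C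
Reagents that add atoms: none
Why: Proposed new method: the cationic Rh(I) bisphosphine should add oxidatively into the aldehyde C–H bond of 21 to give an acyl rhodium(III) hydride that the adjacent aryl vinyl ether oxygen can hold in a five-membered chelate, the coordinated olefin then inserts with hydride going to C2 and rhodium to the terminal carbon C3, and C3–C4 reductive elimination releases ketone 22 and Rh(I). The closest known reaction type is the rhodium-catalysed enantioselective intramolecular olefin hydroacylation assisted by a chelating ether or sulfide, established for cyclopentanones and seven-membered benzo-fused ketones but not for a six-membered closure onto an enol ether. Ring C closes in the 6-endo-trig mode through a seven-membered acyl alkyl rhodacycle. C2, the only stereocentre, is set under catalyst control, the chiral bisphosphine choosing the face of the 1,1-disubstituted vinyl ether to which hydride is delivered. The step needs endo over exo insertion, hydroacylation over decarbonylation and an untouched side chain: the exo path would require a tertiary α-aryl-α-aryloxy alkyl rhodium and a quaternary carbon, oxygen chelation and the ortho placement keep the olefin at the acyl rhodium hydride, the vinyl ether has no allylic hydrogen to isomerise, and the remote trisubstituted olefin and the four bulky silyl ethers are poor ligands. The hindered pyridine and an acid-free catalyst keep the electron-rich enol ether from acid-induced addition to the aldehyde.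

Step 14
Reactants: 22 (2S)-2-[3,4-bis(tert-butyldimethylsilyloxy)phenyl]-7-(tert-butyldimethylsilyloxy)-8-[(Z)-4-(tert-butyldimethylsilyloxy)-3-methylbut-2-enyl]chroman-4-one
Product: 23 (2S)-2-(3,4-dihydroxyphenyl)-7-hydroxy-8-[(2Z)-4-hydroxy-3-methylbut-2-en-1-yl]-2,3-dihydro-4H-chromen-4-one
Conditions: HF·pyridine, excess pyridine, THF, 0 °C → rt, under Ar
Reagents that add atoms: none
Why: Fluoride-mediated global desilylation under buffered, weakly acidic conditions removes all four TBS groups without the base that would open the flavanone by retro-oxa-Michael reaction (which would racemise C2) and without strong acid that could cyclise the phenol onto the side chain.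

Compound list
1 | tert-butyldimethyl(prop-2-yn-1-yloxy)silane | C#CCO[Si](C)(C)C(C)(C)C | starting material
2 | [3-(tert-butyldimethylsilyloxy)prop-1-yn-1-yl]lithium (not isolated) | [Li]C#CCO[Si](C)(C)C(C)(C)C | intermediate
3 | ethyl 4-(tert-butyldimethylsilyloxy)but-2-ynoate | CCOC(=O)C#CCO[Si](C)(C)C(C)(C)C | intermediate
4 | lithium methyl[(E)-1-(ethoxycarbonyl)-2-methyl-3-(tert-butyldimethylsilyloxy)prop-1-enyl]cuprate, Me and Cu cis (not isolated) | [Li+].CCOC(=O)/C([Cu-]C)=C(/C)CO[Si](C)(C)C(C)(C)C | intermediate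
5 | ethyl (Z)-4-(tert-butyldimethylsilyloxy)-3-methylbut-2-enoate | C/C(=C/C(=O)OCC)CO[Si](C)(C)C(C)(C)C | intermediate
6 | (Z)-4-(tert-butyldimethylsilyloxy)-3-methylbut-2-en-1-ol | C/C(=C/CO)CO[Si](C)(C)C(C)(C)C | intermediate
7 | tert-butyl{[(2Z)-4-bromo-2-methylbut-2-en-1-yl]oxy}dimethylsilane | C/C(=C/CBr)CO[Si](C)(C)C(C)(C)C | intermediate
8 | 4-bromoresorcinol (4-bromobenzene-1,3-diol) | Oc1ccc(Br)c(O)c1 | starting material
9 | 1-bromo-2,4-bis(methoxymethoxy)benzene | COCOc1ccc(Br)c(OCOC)c1 | intermediate
10 | [3-bromo-2,6-bis(methoxymethoxy)phenyl]lithium (not isolated) | COCOc1ccc(Br)c(OCOC)c1[Li] | intermediate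
11 | [3-bromo-2,6-bis(methoxymethoxy)phenyl]copper (not isolated) | COCOc1ccc(Br)c(OCOC)c1[Cu] | intermediate
12 | 1-bromo-2,4-bis(methoxymethoxy)-3-[(Z)-4-(tert-butyldimethylsilyloxy)-3-methylbut-2-enyl]benzene | C/C(=C/Cc1c(OCOC)ccc(Br)c1OCOC)CO[Si](C)(C)C(C)(C)C | intermediate
13 | 4-bromo-2-[(Z)-4-hydroxy-3-methylbut-2-enyl]benzene-1,3-diol | C/C(=C/Cc1c(O)ccc(Br)c1O)CO | intermediate
14 | 6-bromo-3-(tert-butyldimethylsilyloxy)-2-[(Z)-4-(tert-butyldimethylsilyloxy)-3-methylbut-2-enyl]phenol | C/C(=C/Cc1c(O[Si](C)(C)C(C)(C)C)ccc(Br)c1O)CO[Si](C)(C)C(C)(C)C | intermediate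
15 | 3,4-dihydroxybenzoic acid (protocatechuic acid) | OC(=O)c1ccc(O)c(O)c1 | starting material
16 | tert-butyldimethylsilyl 3,4-bis(tert-butyldimethylsilyloxy)benzoate (not isolated) | CC(C)(C)[Si](C)(C)OC(=O)c1ccc(O[Si](C)(C)C(C)(C)C)c(O[Si](C)(C)C(C)(C)C)c1 | intermediate
17 | 3,4-bis(tert-butyldimethylsilyloxy)benzoic acid | OC(=O)c1ccc(O[Si](C)(C)C(C)(C)C)c(O[Si](C)(C)C(C)(C)C)c1 | intermediate
18 | 6-bromo-3-(tert-butyldimethylsilyloxy)-2-[(Z)-4-(tert-butyldimethylsilyloxy)-3-methylbut-2-enyl]phenyl 3,4-bis(tert-butyldimethylsilyloxy)benzoate | C/C(=C/Cc1c(O[Si](C)(C)C(C)(C)C)ccc(Br)c1OC(=O)c1ccc(O[Si](C)(C)C(C)(C)C)c(O[Si](C)(C)C(C)(C)C)c1)CO[Si](C)(C)C(C)(C)C | intermediate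
19 | 1-bromo-2-{1-[3,4-bis(tert-butyldimethylsilyloxy)phenyl]vinyloxy}-4-(tert-butyldimethylsilyloxy)-3-[(Z)-4-(tert-butyldimethylsilyloxy)-3-methylbut-2-enyl]benzene | C/C(=C/Cc1c(O[Si](C)(C)C(C)(C)C)ccc(Br)c1OC(=C)c1ccc(O[Si](C)(C)C(C)(C)C)c(O[Si](C)(C)C(C)(C)C)c1)CO[Si](C)(C)C(C)(C)C | intermediate
20 | aryllithium from 19, lithium in place of bromine (not isolated) | C/C(=C/Cc1c(O[Si](C)(C)C(C)(C)C)ccc([Li])c1OC(=C)c1ccc(O[Si](C)(C)C(C)(C)C)c(O[Si](C)(C)C(C)(C)C)c1)CO[Si](C)(C)C(C)(C)C | intermediate
21 | 2-{1-[3,4-bis(tert-butyldimethylsilyloxy)phenyl]vinyloxy}-4-(tert-butyldimethylsilyloxy)-3-[(Z)-4-(tert-butyldimethylsilyloxy)-3-methylbut-2-enyl]benzaldehyde | C/C(=C/Cc1c(O[Si](C)(C)C(C)(C)C)ccc(C=O)c1OC(=C)c1ccc(O[Si](C)(C)C(C)(C)C)c(O[Si](C)(C)C(C)(C)C)c1)CO[Si](C)(C)C(C)(C)C | intermediate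
22 | (2S)-2-[3,4-bis(tert-butyldimethylsilyloxy)phenyl]-7-(tert-butyldimethylsilyloxy)-8-[(Z)-4-(tert-butyldimethylsilyloxy)-3-methylbut-2-enyl]chroman-4-one | C/C(=C/Cc1c(O[Si](C)(C)C(C)(C)C)ccc2c1O[C@H](c1ccc(O[Si](C)(C)C(C)(C)C)c(O[Si](C)(C)C(C)(C)C)c1)CC2=O)CO[Si](C)(C)C(C)(C)C | intermediate
23 | (2S)-2-(3,4-dihydroxyphenyl)-7-hydroxy-8-[(2Z)-4-hydroxy-3-methylbut-2-en-1-yl]-2,3-dihydro-4H-chromen-4-one | C/C(=C/Cc1c(O)ccc2c1O[C@H](c1ccc(O)c(O)c1)CC2=O)CO | target

Total step count: 14. Longest linear sequence: 12 steps (steps 1, 2, 3, 4, 6, 7, 8, 10, 11, 12, 13, 14; from 4-bromoresorcinol it is 9).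

Steps most likely to fail

1. Step 13. What may go wrong: decarbonylation of the acyl rhodium outrunning olefin insertion, exo insertion leading to five-ring closure, acid-induced addition of the enol ether to the aldehyde, or poor facial selectivity in hydride delivery. The fallback uses known chemistry, sets out from 14 and rejoins the route at 22. Phenol 14 is doubly lithiated (MeLi, then t-BuLi, THF, −78 °C) and acylated with N-methoxy-N-methylacetamide to give the 2'-hydroxyacetophenone F1. Heating with DMF dimethyl acetal gives the enaminone F2, which closes on silica gel or with TMSCl to the 2-unsubstituted chromone F3. In parallel, 4-bromocatechol is silylated to 4-bromo-1,2-bis(tert-butyldimethylsilyloxy)benzene F4, and bromine–lithium exchange followed by B(Oi-Pr)3 and mild hydrolysis gives [3,4-bis(tert-butyldimethylsilyloxy)phenyl]boronic acid F5. Palladium(II)/pyridine-oxazoline-catalysed enantioselective conjugate addition of F5 to F3 (Pd(OCOCF3)2, t-BuPyOx of the hand that gives 2S, NH4PF6, H2O, DCE, 60 °C) should then give 22, which is desilylated as in step 14.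

2. Step 6. What may go wrong: bromine scrambling or aryne formation during the amide-base metalation, or a sluggish arylcopper that lets γ-attack and loss of Z geometry compete. The fallback sets out from 7 (with commercial resorcinol) and rejoins at 12; bromine is introduced only after the side chain. Resorcinol is converted with MOMCl/i-Pr2NEt into 1,3-bis(methoxymethoxy)benzene F6. Lithiation at C2 with n-BuLi (THF, 0 °C), transmetalation with CuI and allylation with 7 follow the standard halogen-free resorcinol prenylation protocol and give the 2-allylated arene F7. A second directed lithiation ortho to one MOM ether (s-BuLi, TMEDA, THF, −78 °C) and quench with 1,2-dibromotetrachloroethane should give 12.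

3. Step 8. What may go wrong: insufficient discrimination between the two phenolic hydroxyls, i.e. silylation of the bromine-flanked hydroxyl or incomplete silylation of the other. The fallback sets out from 13 and 17 and rejoins at 18; it reverses the order of events and uses the difference in acidity instead of the difference in size. Acid 17 is converted with 1-chloro-N,N,2-trimethylprop-1-en-1-amine (CH2Cl2, 0 °C) into 3,4-bis(tert-butyldimethylsilyloxy)benzoyl chloride F8. Triol 13 is acylated with F8 under pH control (aq NaHCO3/CH2Cl2, Bu4NHSO4, 0 °C), where only the more acidic ortho-bromophenol is ionised, to give the mono-ester diol F9. TBSCl (2.2 equiv)/imidazole then silylates the remaining phenol and the primary alcohol to give 18.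

Further compounds
F1 | step 13 | 1-{2-hydroxy-4-(tert-butyldimethylsilyloxy)-3-[(Z)-4-(tert-butyldimethylsilyloxy)-3-methylbut-2-enyl]phenyl}ethan-1-one | C/C(=C/Cc1c(O[Si](C)(C)C(C)(C)C)ccc(C(C)=O)c1O)CO[Si](C)(C)C(C)(C)C
F2 | step 13 | (E)-3-(dimethylamino)-1-{2-hydroxy-4-(tert-butyldimethylsilyloxy)-3-[(Z)-4-(tert-butyldimethylsilyloxy)-3-methylbut-2-enyl]phenyl}prop-2-en-1-one | C/C(=C/Cc1c(O[Si](C)(C)C(C)(C)C)ccc(C(=O)/C=C/N(C)C)c1O)CO[Si](C)(C)C(C)(C)C
F3 | step 13 | 7-(tert-butyldimethylsilyloxy)-8-[(Z)-4-(tert-butyldimethylsilyloxy)-3-methylbut-2-enyl]-4H-chromen-4-one | C/C(=C/Cc1c(O[Si](C)(C)C(C)(C)C)ccc2c(=O)ccoc12)CO[Si](C)(C)C(C)(C)C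
F4 | step 13 | 4-bromo-1,2-bis(tert-butyldimethylsilyloxy)benzene | Brc1ccc(O[Si](C)(C)C(C)(C)C)c(O[Si](C)(C)C(C)(C)C)c1
F5 | step 13 | [3,4-bis(tert-butyldimethylsilyloxy)phenyl]boronic acid | OB(O)c1ccc(O[Si](C)(C)C(C)(C)C)c(O[Si](C)(C)C(C)(C)C)c1
F6 | step 6 | 1,3-bis(methoxymethoxy)benzene | COCOc1cccc(OCOC)c1
F7 | step 6 | 1,3-bis(methoxymethoxy)-2-[(Z)-4-(tert-butyldimethylsilyloxy)-3-methylbut-2-enyl]benzene | C/C(=C/Cc1c(OCOC)cccc1OCOC)CO[Si](C)(C)C(C)(C)C
F8 | step 8 | 3,4-bis(tert-butyldimethylsilyloxy)benzoyl chloride | O=C(Cl)c1ccc(O[Si](C)(C)C(C)(C)C)c(O[Si](C)(C)C(C)(C)C)c1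
F9 | step 8 | 6-bromo-3-hydroxy-2-[(Z)-4-hydroxy-3-methylbut-2-enyl]phenyl 3,4-bis(tert-butyldimethylsilyloxy)benzoate | C/C(=C/Cc1c(O)ccc(Br)c1OC(=O)c1ccc(O[Si](C)(C)C(C)(C)C)c(O[Si](C)(C)C(C)(C)C)c1)CO
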